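**Plan**
- Retrosynthesis: the three O–Si bonds are cut first, then C2–C3 of ring C, which leads back to a ring A diazomethyl ketone whose O1 carries a silylated vanillyl group.
- Further back, the diazo carbon comes from the acetyl methyl group, the O1–CH2 bond from a Mitsunobu etherification, and the C6–CMe2 bond from a Claisen shift of a 4-O-prenyl ether of 2,4,6-trihydroxyacetophenone.
- Enabling feature: C2 is a benzylic carbon on O1 and C3 lies alpha to the C4 ketone of ring C, so C3 can be a keto carbenoid and C2 an ether-activated benzylic C–H.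
- Forward: ring A is completed first (prenylation, Claisen shift, stepwise differentiation of the three phenols), the vanillyl unit is attached through O1, and ring C is closed last by forming C2–C3.
- Stereochemistry: the only stereocentre, C2 (S), is set in the ring closure by a chiral dirhodium carboxylate that selects one of two enantiotopic benzylic hydrogens; the final deprotection is buffered so C2 is not scrambled.

Key step: step 9

Remark on numbering: ring A intermediates use acetophenone numbering (C1 bears the acetyl group); O1, C2, C3, C4 and C5–C8 refer to the flavanone.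
Remark on the catalyst: the enantiomer of Rh2(PTTL)4 that delivers the 2S product is the one used in the insertion.

**Step 1**
Reactants: 1 2,4,6-trihydroxyacetophenone; 2 prenyl bromide (1-bromo-3-methylbut-2-ene)
Product: 3 1-[2,6-dihydroxy-4-(3-methylbut-2-en-1-yloxy)phenyl]ethanone
Conditions: K2CO3 (1.1 equiv), 2 (1.05 equiv), acetone, reflux
Reagents that add atoms: none
Why: Williamson etherification: the 4-hydroxyl is the most acidic phenol and the only one not held in a hydrogen bond to the acetyl oxygen, so one equivalent of base and bromide should alkylate it in preference to the two chelated hydroxyls.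

**Step 2**
Reactants: 3 1-[2,6-dihydroxy-4-(3-methylbut-2-en-1-yloxy)phenyl]ethanone
Product: 4 1-[2,4,6-trihydroxy-3-(2-methylbut-3-en-2-yl)phenyl]ethanone
Conditions: N,N-diethylaniline, 200 °C (sealed vessel, microwave), argon, short heating
Reagents that add atoms: none
Why: Aromatic Claisen rearrangement: the [3,3]-shift of the aryl prenyl ether delivers the allyl unit with inversion to C3 (both ortho positions are equivalent) and enolisation of the dienone restores the arene, while the amine solvent holds back acid-promoted addition of the phenols to the new vinyl group.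

**Step 3**
Reactants: 4 1-[2,4,6-trihydroxy-3-(2-methylbut-3-en-2-yl)phenyl]ethanone
Product: 5 1-[4-(tert-butyldimethylsilyloxy)-2,6-dihydroxy-3-(2-methylbut-3-en-2-yl)phenyl]ethanone
Conditions: TBSCl (1.05 equiv), Et3N (1.1 equiv), CH2Cl2, 0 °C
Reagents that add atoms: tert-butyldimethylsilyl chloride, CC(C)(C)[Si](C)(C)Cl
Why: Selective O-silylation: only the 4-hydroxyl (para to the acetyl group, not chelated) is acidic enough to be deprotonated by one equivalent of amine, so the single equivalent of silyl chloride should be taken up there.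

**Step 4**
Reactants: 6 vanillin (4-hydroxy-3-methoxybenzaldehyde)
Product: 7 4-(tert-butyldimethylsilyloxy)-3-methoxybenzaldehyde
Conditions: TBSCl, imidazole, CH2Cl2, rt
Reagents that add atoms: tert-butyldimethylsilyl chloride, CC(C)(C)[Si](C)(C)Cl
Why: Standard imidazole-promoted silylation of an unhindered phenol.

**Step 5**
Reactants: 7 4-(tert-butyldimethylsilyloxy)-3-methoxybenzaldehyde
Product: 8 [4-(tert-butyldimethylsilyloxy)-3-methoxyphenyl]methanol
Conditions: NaBH4, EtOH–THF, 0 °C
Reagents that add atoms: none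
Why: Borohydride reduction of an aryl aldehyde to the benzylic alcohol, brief and cold so that the aryl silyl ether is retained.

**Step 6**
Reactants: 5 1-[4-(tert-butyldimethylsilyloxy)-2,6-dihydroxy-3-(2-methylbut-3-en-2-yl)phenyl]ethanone; 8 [4-(tert-butyldimethylsilyloxy)-3-methoxyphenyl]methanol
Product: 9 1-[4-(tert-butyldimethylsilyloxy)-6-{[4-(tert-butyldimethylsilyloxy)-3-methoxybenzyl]oxy}-2-hydroxy-3-(2-methylbut-3-en-2-yl)phenyl]ethanone
Conditions: PPh3, DIAD, THF, 0 °C → rt
Reagents that add atoms: none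
Why: Mitsunobu etherification of a phenol with a primary benzylic alcohol: the C2 hydroxyl is shielded by the tertiary alkyl group and keeps the hydrogen bond to the ketone, so the open C6 hydroxyl should be alkylated, under neutral conditions that leave both aryl silyl ethers intact.

**Step 7**
Reactants: 9 1-[4-(tert-butyldimethylsilyloxy)-6-{[4-(tert-butyldimethylsilyloxy)-3-methoxybenzyl]oxy}-2-hydroxy-3-(2-methylbut-3-en-2-yl)phenyl]ethanone
Product: 10 1-[2,4-bis(tert-butyldimethylsilyloxy)-6-{[4-(tert-butyldimethylsilyloxy)-3-methoxybenzyl]oxy}-3-(2-methylbut-3-en-2-yl)phenyl]ethanone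
Conditions: TBSOTf (1.5 equiv), 2,6-lutidine, CH2Cl2, 0 °C → rt; aqueous citric acid work-up
Reagents that add atoms: tert-butyldimethylsilyl trifluoromethanesulfonate, CC(C)(C)[Si](C)(C)OS(=O)(=O)C(F)(F)F
Why: Silylation with a silyl triflate, which is reactive enough for a chelated phenol flanked by a tertiary alkyl group, with a weak pyridine base that limits enol silylation of the acetyl group (any enol silyl ether would be hydrolysed in the acidic work-up).

**Step 8**
Reactants: 10 1-[2,4-bis(tert-butyldimethylsilyloxy)-6-{[4-(tert-butyldimethylsilyloxy)-3-methoxybenzyl]oxy}-3-(2-methylbut-3-en-2-yl)phenyl]ethanone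
Product: 12 2-diazo-1-[2,4-bis(tert-butyldimethylsilyloxy)-6-{[4-(tert-butyldimethylsilyloxy)-3-methoxybenzyl]oxy}-3-(2-methylbut-3-en-2-yl)phenyl]ethanone, via trifluoroacetyl diketone 11 (not isolated)
Conditions: LiN(SiMe3)2, THF, −78 °C; CF3CO2CH2CF3, −78 °C; 5% aq. HCl quench; then MsN3, Et3N, H2O, MeCN, rt
Reagents that add atoms: methanesulfonyl azide, CS(=O)(=O)N=[N+]=[N-] (the two diazo nitrogens); 2,2,2-trifluoroethyl trifluoroacetate, O=C(OCC(F)(F)F)C(F)(F)F (trifluoroacetyl group of 11 only, lost again)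
Why: Detrifluoroacetylative diazo transfer: C-trifluoroacetylation of the kinetic lithium enolate activates the methyl carbon for diazo transfer from the sulfonyl azide, and loss of the trifluoroacetyl group as its N-sulfonyl amide leaves the diazomethyl ketone without touching the silyl or benzyl ethers.

**Step 9**
Reactants: 12 2-diazo-1-[2,4-bis(tert-butyldimethylsilyloxy)-6-{[4-(tert-butyldimethylsilyloxy)-3-methoxybenzyl]oxy}-3-(2-methylbut-3-en-2-yl)phenyl]ethanone
Product: 13 (2S)-5,7-bis(tert-butyldimethylsilyloxy)-2-[4-(tert-butyldimethylsilyloxy)-3-methoxyphenyl]-6-(2-methylbut-3-en-2-yl)-2,3-dihydro-4H-chromen-4-one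
Conditions: Rh2(PTTL)4 (dirhodium tetrakis[N-phthaloyl-tert-leucinate], 2 mol%, its enantiomer chosen for 13), toluene, 4 Å molecular sieves, 0 °C, slow addition of 12
Reagents that add atoms: none
Why: The dirhodium tetracarboxylate (divalent rhodium) binds the diazo carbon, N2 leaves, and the electrophilic carbenoid carbon (C3) inserts into one C–H bond of the O1-bound benzylic CH2 through a three-centre transition state with hydride-transfer character, forming C2–C3; the closest known reaction type is the chiral dirhodium carboxylate-catalysed cyclisation of 2-alkoxyaryl diazoketones to chroman-4-ones, together with insertions of this catalyst into benzyl ether C–H bonds. Ring C closes as a six-membered ring by a 1,6-insertion that joins the carbenoid carbon to the benzylic carbon across C4, C4a, C8a and O1. The C2 stereocentre is set by the chiral pocket of the four phthalimido-tert-leucinate ligands, which tell apart the two enantiotopic benzylic hydrogens, the substrate having no other stereocentre. The step needs site selectivity, which the substrate secures because the C5 silyl ether offers no C–H within reach and is a hindered, poor ylide donor, the vinyl group on C6 sits meta to the acyl carbon and cannot reach the carbenoid, and the benzylic C–H is made strongly hydridic by O1 and the 4-silyloxy-3-methoxyphenyl ring. It also needs chemoselectivity against oxonium ylide formation at O1 followed by a Stevens [1,2]-shift to a 2-benzylbenzofuran-3-one, which is the main risk and should be held back by the low basicity of an aryl ether oxygen conjugated to the ortho acyl group, by the non-polar solvent and by the carboxylate ligands.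

**Step 10**
Reactants: 13 (2S)-5,7-bis(tert-butyldimethylsilyloxy)-2-[4-(tert-butyldimethylsilyloxy)-3-methoxyphenyl]-6-(2-methylbut-3-en-2-yl)-2,3-dihydro-4H-chromen-4-one
Product: 14 (2S)-5,7-dihydroxy-2-(4-hydroxy-3-methoxyphenyl)-6-(2-methylbut-3-en-2-yl)-2,3-dihydro-4H-chromen-4-one
Conditions: Bu4NF (3.5 equiv), AcOH (4 equiv), THF, 0 °C → rt
Reagents that add atoms: none
Why: Fluoride-induced desilylation frees the three phenols, and the acetic acid buffer keeps them protonated so that ring C is not opened by retro-oxa-Michael elimination and C2 keeps its configuration.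

**Compound list**
1 | 2,4,6-trihydroxyacetophenone | CC(=O)c1c(O)cc(O)cc1O | starting material
2 | prenyl bromide (1-bromo-3-methylbut-2-ene) | CC(C)=CCBr | starting material
3 | 1-[2,6-dihydroxy-4-(3-methylbut-2-en-1-yloxy)phenyl]ethanone | CC(=O)c1c(O)cc(OCC=C(C)C)cc1O | intermediate
4 | 1-[2,4,6-trihydroxy-3-(2-methylbut-3-en-2-yl)phenyl]ethanone | CC(=O)c1c(O)cc(O)c(C(C)(C)C=C)c1O | intermediate
5 | 1-[4-(tert-butyldimethylsilyloxy)-2,6-dihydroxy-3-(2-methylbut-3-en-2-yl)phenyl]ethanone | CC(=O)c1c(O)cc(O[Si](C)(C)C(C)(C)C)c(C(C)(C)C=C)c1O | intermediate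
6 | vanillin | COc1cc(C=O)ccc1O | starting material
7 | 4-(tert-butyldimethylsilyloxy)-3-methoxybenzaldehyde | COc1cc(C=O)ccc1O[Si](C)(C)C(C)(C)C | intermediate
8 | [4-(tert-butyldimethylsilyloxy)-3-methoxyphenyl]methanol | COc1cc(CO)ccc1O[Si](C)(C)C(C)(C)C | intermediate
9 | 1-[4-(tert-butyldimethylsilyloxy)-6-{[4-(tert-butyldimethylsilyloxy)-3-methoxybenzyl]oxy}-2-hydroxy-3-(2-methylbut-3-en-2-yl)phenyl]ethanone | CC(=O)c1c(OCc2ccc(O[Si](C)(C)C(C)(C)C)c(OC)c2)cc(O[Si](C)(C)C(C)(C)C)c(C(C)(C)C=C)c1O | intermediate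
10 | 1-[2,4-bis(tert-butyldimethylsilyloxy)-6-{[4-(tert-butyldimethylsilyloxy)-3-methoxybenzyl]oxy}-3-(2-methylbut-3-en-2-yl)phenyl]ethanone | CC(=O)c1c(OCc2ccc(O[Si](C)(C)C(C)(C)C)c(OC)c2)cc(O[Si](C)(C)C(C)(C)C)c(C(C)(C)C=C)c1O[Si](C)(C)C(C)(C)C | intermediate
11 | 1-[2,4-bis(tert-butyldimethylsilyloxy)-6-{[4-(tert-butyldimethylsilyloxy)-3-methoxybenzyl]oxy}-3-(2-methylbut-3-en-2-yl)phenyl]-4,4,4-trifluorobutane-1,3-dione (not isolated) | O=C(CC(=O)C(F)(F)F)c1c(OCc2ccc(O[Si](C)(C)C(C)(C)C)c(OC)c2)cc(O[Si](C)(C)C(C)(C)C)c(C(C)(C)C=C)c1O[Si](C)(C)C(C)(C)C | intermediate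
12 | 2-diazo-1-[2,4-bis(tert-butyldimethylsilyloxy)-6-{[4-(tert-butyldimethylsilyloxy)-3-methoxybenzyl]oxy}-3-(2-methylbut-3-en-2-yl)phenyl]ethanone | [N-]=[N+]=CC(=O)c1c(OCc2ccc(O[Si](C)(C)C(C)(C)C)c(OC)c2)cc(O[Si](C)(C)C(C)(C)C)c(C(C)(C)C=C)c1O[Si](C)(C)C(C)(C)C | intermediate
13 | (2S)-5,7-bis(tert-butyldimethylsilyloxy)-2-[4-(tert-butyldimethylsilyloxy)-3-methoxyphenyl]-6-(2-methylbut-3-en-2-yl)-2,3-dihydro-4H-chromen-4-one | C=CC(C)(C)c1c(O[Si](C)(C)C(C)(C)C)cc2c(c1O[Si](C)(C)C(C)(C)C)C(=O)C[C@@H](c1ccc(O[Si](C)(C)C(C)(C)C)c(OC)c1)O2 | intermediate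
14 | (2S)-5,7-dihydroxy-2-(4-hydroxy-3-methoxyphenyl)-6-(2-methylbut-3-en-2-yl)-2,3-dihydro-4H-chromen-4-one | C=CC(C)(C)c1c(O)cc2c(c1O)C(=O)C[C@@H](c1ccc(O)c(OC)c1)O2 | target

**Step count**
Total: 10 steps. Longest linear sequence: 8 steps (steps 1, 2, 3, 6, 7, 8, 9, 10, from 2,4,6-trihydroxyacetophenone); steps 4 and 5 form the two-step vanillyl branch.

**Steps most likely to fail**

Step 9. The carbenoid may be captured by the lone pair of O1 instead of the C–H bond, and the oxonium ylide would then hand the electron-rich benzyl group to carbon and give a benzofuranone. The catalyst may also discriminate the two benzylic hydrogens poorly. The fallback gives up the carbenoid and forms the C2–aryl bond instead, setting out from 10. Oxidative cleavage of the electron-rich benzyl ether (DDQ, CH2Cl2–water), which then has served only as a protecting group for O1, should give 1-[2,4-bis(tert-butyldimethylsilyloxy)-6-hydroxy-3-(2-methylbut-3-en-2-yl)phenyl]ethanone F1 with the ring-closing oxygen unambiguously defined. Condensation with N,N-dimethylformamide dimethyl acetal in toluene would give the enaminone (E)-3-(dimethylamino)-1-[2,4-bis(tert-butyldimethylsilyloxy)-6-hydroxy-3-(2-methylbut-3-en-2-yl)phenyl]prop-2-en-1-one F2. Warming F2 in acetic acid should close it to 5,7-bis(tert-butyldimethylsilyloxy)-6-(2-methylbut-3-en-2-yl)-4H-chromen-4-one F3. Asymmetric conjugate addition of [4-(tert-butyldimethylsilyloxy)-3-methoxyphenyl]boronic acid F4 (from commercial 4-hydroxy-3-methoxyphenylboronic acid and TBSCl) would then be run with Pd(OCOCF3)2, the enantiomer of the tert-butyl pyridine-oxazoline ligand that gives 2S, NH4PF6 and water in 1,2-dichloroethane. This should give 13, where the route is rejoined before step 10.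

Step 2. At 200 °C the prenyl group may be lost, a free phenol may add to the new vinyl group to give a dihydrobenzofuran, and further sigmatropic shifts may follow. The fallback sets out from 3 and blocks all phenols during the rearrangement. Acetylation (Ac2O, pyridine) should give 2-acetyl-5-(3-methylbut-2-en-1-yloxy)-1,3-phenylene diacetate F5. Heating F5 in N,N-diethylaniline with Ac2O and NaOAc should trap the phenol released by the Claisen shift as it forms, giving 2-acetyl-4-(2-methylbut-3-en-2-yl)benzene-1,3,5-triyl triacetate F6. Cold methanolysis (K2CO3, MeOH, 0 °C) would return 4.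

Step 7. Silylation of the phenol wedged between the acetyl and tertiary alkyl groups may be slow or incomplete, with silylation of the ketone enol taking over. The fallback sets out from 9 and carries this oxygen as the smaller triethylsilyl ether. TESOTf and 2,6-lutidine should give 1-[4-(tert-butyldimethylsilyloxy)-6-{[4-(tert-butyldimethylsilyloxy)-3-methoxybenzyl]oxy}-3-(2-methylbut-3-en-2-yl)-2-(triethylsilyloxy)phenyl]ethanone F7. The diazo transfer of step 8 would pass through the trifluoroacetyl diketone F8 to the diazoketone 2-diazo-1-[4-(tert-butyldimethylsilyloxy)-6-{[4-(tert-butyldimethylsilyloxy)-3-methoxybenzyl]oxy}-3-(2-methylbut-3-en-2-yl)-2-(triethylsilyloxy)phenyl]ethanone F9. The insertion of step 9 should give (2S)-7-(tert-butyldimethylsilyloxy)-2-[4-(tert-butyldimethylsilyloxy)-3-methoxyphenyl]-6-(2-methylbut-3-en-2-yl)-5-(triethylsilyloxy)-2,3-dihydro-4H-chromen-4-one F10. The buffered fluoride of step 10 removes all three silyl groups and returns the route at 14.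

**Further compounds**
F1 | step 9 | 1-[2,4-bis(tert-butyldimethylsilyloxy)-6-hydroxy-3-(2-methylbut-3-en-2-yl)phenyl]ethanone | CC(=O)c1c(O)cc(O[Si](C)(C)C(C)(C)C)c(C(C)(C)C=C)c1O[Si](C)(C)C(C)(C)C
F2 | step 9 | (E)-3-(dimethylamino)-1-[2,4-bis(tert-butyldimethylsilyloxy)-6-hydroxy-3-(2-methylbut-3-en-2-yl)phenyl]prop-2-en-1-one | CN(C)/C=C/C(=O)c1c(O)cc(O[Si](C)(C)C(C)(C)C)c(C(C)(C)C=C)c1O[Si](C)(C)C(C)(C)C
F3 | step 9 | 5,7-bis(tert-butyldimethylsilyloxy)-6-(2-methylbut-3-en-2-yl)-4H-chromen-4-one | O=c1ccoc2cc(O[Si](C)(C)C(C)(C)C)c(C(C)(C)C=C)c(O[Si](C)(C)C(C)(C)C)c12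
F4 | step 9 | [4-(tert-butyldimethylsilyloxy)-3-methoxyphenyl]boronic acid | COc1cc(B(O)O)ccc1O[Si](C)(C)C(C)(C)C
F5 | step 2 | 2-acetyl-5-(3-methylbut-2-en-1-yloxy)-1,3-phenylene diacetate | CC(=O)Oc1cc(OCC=C(C)C)cc(OC(C)=O)c1C(C)=O
F6 | step 2 | 2-acetyl-4-(2-methylbut-3-en-2-yl)benzene-1,3,5-triyl triacetate | CC(=O)Oc1cc(OC(C)=O)c(C(C)(C)C=C)c(OC(C)=O)c1C(C)=O
F7 | step 7 | 1-[4-(tert-butyldimethylsilyloxy)-6-{[4-(tert-butyldimethylsilyloxy)-3-methoxybenzyl]oxy}-3-(2-methylbut-3-en-2-yl)-2-(triethylsilyloxy)phenyl]ethanone | CC(=O)c1c(OCc2ccc(O[Si](C)(C)C(C)(C)C)c(OC)c2)cc(O[Si](C)(C)C(C)(C)C)c(C(C)(C)C=C)c1O[Si](CC)(CC)CC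
F8 | step 7 | 1-[4-(tert-butyldimethylsilyloxy)-6-{[4-(tert-butyldimethylsilyloxy)-3-methoxybenzyl]oxy}-3-(2-methylbut-3-en-2-yl)-2-(triethylsilyloxy)phenyl]-4,4,4-trifluorobutane-1,3-dione | O=C(CC(=O)C(F)(F)F)c1c(OCc2ccc(O[Si](C)(C)C(C)(C)C)c(OC)c2)cc(O[Si](C)(C)C(C)(C)C)c(C(C)(C)C=C)c1O[Si](CC)(CC)CC
F9 | step 7 | 2-diazo-1-[4-(tert-butyldimethylsilyloxy)-6-{[4-(tert-butyldimethylsilyloxy)-3-methoxybenzyl]oxy}-3-(2-methylbut-3-en-2-yl)-2-(triethylsilyloxy)phenyl]ethanone | [N-]=[N+]=CC(=O)c1c(OCc2ccc(O[Si](C)(C)C(C)(C)C)c(OC)c2)cc(O[Si](C)(C)C(C)(C)C)c(C(C)(C)C=C)c1O[Si](CC)(CC)CC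
F10 | step 7 | (2S)-7-(tert-butyldimethylsilyloxy)-2-[4-(tert-butyldimethylsilyloxy)-3-methoxyphenyl]-6-(2-methylbut-3-en-2-yl)-5-(triethylsilyloxy)-2,3-dihydro-4H-chromen-4-one | C=CC(C)(C)c1c(O[Si](C)(C)C(C)(C)C)cc2c(c1O[Si](CC)(CC)CC)C(=O)C[C@@H](c1ccc(O[Si](C)(C)C(C)(C)C)c(OC)c1)O2
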